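The question for each flask is which form holds most of the substrate at the end, and how much of it.

all flasks: substrate 0.23 M; partner 0.299 M; time 50 min

|  | temperature |
|---|---|
| south-east | 25 °C |
| east | 45 °C |
| south-west | 35 °C |

    substrate + partner → intermediate A (k1 = 0.027 M⁻¹ min⁻¹, Ea1 = 77.0 kJ mol⁻¹)
    substrate ⇌ intermediate B (K2 = 5.0, k2 = 0.034 min⁻¹, Ea2 = 81.0 kJ mol⁻¹, ΔH2 = 44.0 kJ mol⁻¹)
    partner + intermediate A ⇌ intermediate C (K3 = 6.4 M⁻¹, k3 = 0.026 M⁻¹ min⁻¹, Ea3 = 53.0 kJ mol⁻¹, ΔH3 = −85.0 kJ mol⁻¹)
    intermediate B → intermediate D (k4 = 0.017 min⁻¹, Ea4 = 101 kJ mol⁻¹)
    intermediate D → product (k5 = 0.0099 min⁻¹, Ea5 = 90.0 kJ mol⁻¹)
    (constants at 25 °C)

- constants are those at 25 °C; use the activation energies and enthalpies for any other temperature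

- which of these there is most of at the end, counted by the substrate in it, south-east (substrate / intermediate D / intermediate A / intermediate B / product)
- which of these there is most of at the end, counted by the substrate in it, east (substrate / intermediate D / intermediate A / intermediate B / product)
- which of these there is most of at the end, counted by the substrate in it, south-west (substrate / intermediate D / intermediate A / intermediate B / product)
- the largest of these amounts at the end, in percent of the substrate charged, south-east
- the largest of these amounts at the end, in percent of the substrate charged, east
- the largest of these amounts at the end, in percent of the substrate charged, south-west

The main line runs from substrate through intermediate B and intermediate D to product. Each of its links has a lifetime, one over its forward rate constant at the flask's temperature. This reckoning adds the lifetimes of the line and divides the time by the sum.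

South-east, 25 °C: the lifetimes add up to 189 min, which gives 0.264.

East, 45 °C: the lifetimes add up to 18.6 min, which gives 2.69.

South-west, 35 °C: the first two links take 25.9 min, and the lifetimes of the whole line add up to 57.0 min, which gives 0.878.

This number, the time over the summed lifetimes of the line, is the chain turnover count. It says how many times an average piece of substrate could walk the whole line.

South-east gets less than one turnover. Its time is longer than the first lifetime but shorter than the first two together, so this reckoning commits to intermediate B.

East gets more than two turnovers, so it commits to product. One number is not enough here, though. At the start in east, substrate goes to intermediate B, by the forward rate alone, 4.7 times as fast as it goes to intermediate A, and if that share held, product in east would stop near 82.3%.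

South-west is the hard case. Its time lies past the first two lifetimes but short of the whole line, so the mean walker stands at intermediate D, and this reckoning commits to intermediate D, narrowly.

The forecast gives intermediate B at 37.5% south-east, product at 80% east and product at 42% south-west. Its grounds are that “the high activation energies of those steps and the endothermic shift towards B push the material through to product”. It differs from this reckoning on south-west.

South-east ends with intermediate B at 37.7%. East ends with product at 80.6%. South-west ends with product at 42.3%, and intermediate D there holds 30.1%. The forecast stands within its margins, and the call for south-west here does not.

East has nearly stopped at 50 min: product stands at 80.6% and reaches 82.4% by 500 min. A flask like east kept at 20 °C gets 0.140 turnovers and holds 39.9% intermediate B with 1.10% product. South-east is far from rest: by 500 min it has 2.64 turnovers, about east's count, and product climbs from 5.04% to 75.3%. Meanwhile intermediate A falls from 13.7% to 9.71% and intermediate C rises from 3.09% to 13.1%.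

The constants used here are invented; the flask was simulated.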